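At late times the dusk readings change little: E reads 44.7% at 50.0 h and 45.2% at 72.0 h, while a reading scatters by 1 percentage point. So what should we expect at that level?

in all of them: G 20 mM

| flask | Z | X | temperature | remark | time |
|---|---|---|---|---|---|
| dusk | 26 mM | 40 mM | 25 °C | the very flask that is asked about, followed so far |  |
| midnight | 17 mM | 40 mM | 31 °C | run made earlier |  |
| flask | 26.0 mM | 40.0 mM | 25 °C |  | 5.0 d |

| dusk: time / h | dusk: E / % | midnight: time / h | midnight: E / % |
|---|---|---|---|
| 12.0 | 27.0 | 0.833 | 3.9 |
| 25.0 | 36.7 | 1.50 | 6.1 |
| 40.0 | 40.4 | 2.50 | 10.0 |
| 50.0 | 44.7 | 3.00 | 12.8 |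
| 60.0 | 43.8 | 4.00 | 15.4 |
| 72.0 | 45.2 | 5.00 | 16.8 |

(each reading ± 1 percentage point)

- north: at 5.0 d add Z, 50.0% of the amount charged, then wait 10 d
- east: change nothing and wait 10 d more
- north-west: at 5.0 d take out 90% of the E then present, then wait 10 d
- north-east: at 5.0 d raise the temperature by 15 K, then wait 10 d

- removed E is counted in
- steps under discussion: G + Z <-> E; X + Z <-> L; X <-> D
- additions bring no volume worth counting

* E, in percent of the G first charged, at 5.0 d
* which option adds most E ("none" when 2 percentage points or less is all one gets) (north / east / north-west / north-east / none)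
* E present, with what was taken out counted in, in percent of the G first charged, after east
* E present, with what was taken out counted in, in percent of the G first charged, after north-west

Two extreme versions of the flask can be solved in the head. If X left Z untouched and G + Z ran one way, Z would stand at 1.30 equivalents to G, more than G needs, and the ceiling for E would be the whole charge of G. If instead X is a rival as fast as G and both steps run one way, Z is shared in proportion to the charges and each substrate reaches the same conversion. We call this conversion the coverage 43.3%: the charge of Z divided by the summed charges of G and X. For one-way, one-to-one steps of equal speed, control changes hands where coverage crosses one. Below that crossing Z is the limiting reagent of this second version, and in this flask c(Z) is less than c(G) + c(X).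

The last dusk reading lies between these versions, near the second, 1.9 points above the coverage. We therefore commit to E close to that reading at 5.0 d. Raising Z by 50.0% lifts the coverage to 65.0%, a gain of 22 points. Coverage assumes one-way steps, so it says nothing about north-west or north-east.

The forecast gives 45.7% now, 46% after east and 46.5% after north-west, and it picks north, holding that “Heating likewise gains little”.

The flask gives 46.8% at 5.0 d, 49.8% after east and 64.2% after north-west. The best option is north-east, which adds 28 points, while north adds 20 points.

    G + Z ⇌ E (K = 375 /M, k = 4.71 × 10⁻⁴ /M/s, Ea = 77.0 kJ/mol, ΔH = 28.0 kJ/mol)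
    X + Z ⇌ L (K = 220 /M, k = 4.94 × 10⁻⁴ /M/s, Ea = 57.0 kJ/mol, ΔH = −80.0 kJ/mol)
    X ⇌ D (K = 0.178, k = 3.44 × 10⁻⁵ /s, Ea = 103 kJ/mol, ΔH = −22.0 kJ/mol)
    (constants at 25 °C)

Coverage stands 3.5 points below E in this flask at 5.0 d, and Z keeps 10.4% of its charge at 120 h. The relaxation half-life of G + Z and E by that step alone at 120 h, 25.5 h, is shorter than 5.0 d, yet this flask is not quite at rest: by 1200 h E reaches 50.1%, a further 3.3 points. Over that time G falls to 49.9%, L slips from 13.9 mM to 13.3 mM, and Z holds at 10.3%.

With 160 mM of X, coverage drops to 14.4%, so E should fall to about that. The computed neighbour gives 19.0%, with 3.1% of Z left.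

The data stem from a simulated flask from invented constants, and the scatter is random.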